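## Structural features

The target is a diarylmethane with no other ring or chain: ring A carries CH2OH on C1, H on C2, hydroxyls on C3 and C4, bromine on C5 and the bridging CH2 on C6; ring B carries the bridge on C1', bromines on C2' and C3', hydroxyls on C4' and C5' and H on C6'. There is no stereocentre, so every selectivity question is one of position. The fragile groups are the two catechols (oxidation to o-quinones, above all in base), the C1 hydroxymethyl group, which is para to the C4 hydroxyl and ionises through a p-quinone methide, and the three aryl C–Br bonds (dissolving metals, hydrogenolysis, halogen–metal exchange). The real difficulty lies in ring A: two carbon arms stand ortho to each other on C1 and C6, the bridge is flanked by the C5 bromine, and C5 has to be brominated while C2 and C6', on rings of similar activation, stay unsubstituted. The key step uses the fact that C2–C3–C4–C5 with oxygens on C3 and C4 is a 2,3-dioxygenated butadiene, and that C1 and C6 with both arms attached are the two carbons of an alkyne. Ring A can therefore be built by forming C1–C2 and C5–C6. Ring B has the pattern of vanillin brominated twice, so it is taken from an arene and not built.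

## Logic of the disconnections

16 back to 14 (through 15). The three aryl O–CH3 bonds are the last to be cleaved, and the benzylic C–O bond is re-formed in the same operation. The catechols and the p-hydroxybenzylic alcohol thus appear only at the very end, and everything before handles a robust trimethyl ether. The demand is that a boron trihalide does not leave a p-alkoxybenzylic alcohol untouched: it turns it into the bromide 15. The step is therefore planned as demethylation plus hydrolysis, and the hydrolysis must run dilute and without oxygen.

14 back to 13. The two C–H bonds of the hydroxymethyl carbon are traded for the ester C=O and C–OMe, and the ring B phenol for its pivalate. The ester is kept this long because it does three jobs earlier: it activates the alkyne, survives strong acid, and shields C2. One hydride step removes both acyl groups. The hydride must spare three aryl bromides.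

13 back to 12. The C5–Br bond is cut. C5 derives from a terminal CH2 of the diene and cannot carry a halogen through cycloaddition and aromatisation, so this bromine has to come late. The forward step must choose C5 over C2 and over C6'. The C1 ester, ortho to C2 and only meta to C5, settles the first choice. The second is the reason for a change in protecting group: with a methyl ether on the C4' oxygen, C6' would be almost as reactive as C5, and the ring B benzyl group would be a good leaving group for ipso attack at C6. The C4' oxygen is therefore carried as a pivalate, which deactivates ring B and is removed for free in the ester reduction.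

12 back to 11. The two C–H bonds of the bridge are traded for a C=O. The ketone is what makes the alkyne doubly activated, and it comes directly from an aldehyde. The deoxygenation must avoid metals and hydrogen (aryl bromides) and must cope with a neighbouring ester that can capture the benzhydrol as a lactone.

11 back to 10. One C–H bond each at C2 and C5 is restored, which turns the arene into a 1,4-cyclohexadiene. The forward step is a dehydrogenation driven by aromatisation.

10 back to 8 and 9. C1–C2 and C5–C6 are cut. This takes ring A apart into a symmetrical diene and an alkyne that already bears both arms, so the crowded ortho pair is never made by substitution on a filled arene. The forward step needs a doubly activated alkyne and no regiocontrol.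

8 back to 7, then to 4 and 5 (through 6). The bond between the carbinol carbon and the alkyne carbon is cut after adjusting the oxidation level. This reduces the ynone to an aldehyde and a three-carbon ester. The forward addition needs a non-nucleophilic base at low temperature because of the aryl bromides and the aryl ester, and the oxidation must be neutral because 8 is a strong Michael acceptor.

4 back to 3, then to 1 (through 2). The aryl O–acyl bond and the C2'–Br and C3'–Br bonds are cut. Both bromines go in under the direction of the free phenol and the methoxy group of 1, which is established arene chemistry. The second bromination needs a Lewis acid because the ring is then deactivated.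

## Other disconnections considered

Alternative 1: The cut is at C6–C5 and C6–C1 of ring A. C1 to C5, both ring oxygens and the C1 arm come from the doubly protected kojic acid A2 (5-benzyloxy-2-(methoxymethyl)-4H-pyran-4-one); C6, the bridge and ring B come from the 2-arylethylphosphonium salt A3. In the forward direction the ylide of A3 would add to the unsubstituted carbon next to the ring oxygen of A2, the 2H-pyran so formed would open, and an intramolecular Wittig reaction on the freed ketone would close the benzene ring to give the phenol A1 with loss of the phosphine oxide.
- In favour: the starting material is cheap and already holds five of the six ring carbons with the right oxygens. Both arms arrive at their final oxidation level, so no ketone deoxygenation and no ester reduction are needed. The C3 and C4 oxygens come out differentiated. On these three points it is the equal or the better of the chosen plan.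
- Against: conversion of pyran rings into benzenes by phosphorus ylides is secure for pyrylium salts, whereas a neutral 4-pyranone would face a strongly basic, non-stabilised ylide that can deprotonate or attack elsewhere. A3 needs a two-carbon homologation of the ring B aldehyde. The free C3 phenol of A1 directs an electrophile to C2, its only free ortho position, so the phenol would have to be masked as an ester before C5 can be brominated.
- Comparison: structurally attractive and about equal in step count, but mechanistically much less predictable than a concerted cycloaddition of a symmetrical diene.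

Alternative 2: The cut is the bond between C1 and the hydroxymethyl carbon. That carbon and its oxygen are traced to the O–CH2–O unit of the methoxymethyl ether A5 of a fully brominated diarylmethanol. In the forward direction TMSOTf would ionise the acetal to an oxocarbenium ion, C1 of ring A (para to the C4 methoxy group) would attack it, and the 1-arylphthalan A4 would form. Ionic hydrogenolysis of its doubly benzylic C–O bond would give the tetramethyl ether A6 of the target, in which the old carbinol oxygen has become the hydroxymethyl oxygen.
- In favour: all three bromines are in place before the rings are joined, so no late bromination has to choose between positions. The route is convergent and needs no redox change on the C1 arm. On bromine placement and on steps after the key step it is better than the chosen plan.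
- Against: the five-membered ring must close by arene attack through a three-atom tether, a strained approach, on a ring deactivated by bromine. Ionisation of the diarylmethyl C–O bond to a benzhydryl cation competes with ionisation of the acetal. The diarylmethanol needs an aryl-metal addition in which one of several C–Br bonds must be spared or exchanged selectively. The final hydrogenolysis must stop before the p-methoxybenzylic alcohol of A6 is itself reduced.
- Comparison: better on structure and slightly better on step count, weaker on mechanistic certainty because two ionisations and two reductions must each be selective.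

Alternative 3: The cuts are the three C–Br bonds at C5, C2' and C3'. In the forward direction bromide is oxidised at the anode of an undivided cell and the bromine-free ester A8 is substituted three times to give A7.
- In favour: it is the shortest plan and avoids handling molecular bromine. The free phenols steer the first two bromines to their ortho positions, and the third should go para to the ring B methoxy group, as in the double bromination of vanillin. On step economy and atom economy it is better than the chosen plan.
- Against: the third substitution is far slower than the first two, so the charge needed to complete it also exposes the electron-rich phenols and the diarylmethane CH2 (para to a free phenol) to oxidation. Partly brominated and over-oxidised material is the likely penalty. A7 still needs ester reduction and demethylation, so the sensitive end game is not avoided.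
- Comparison: shortest on paper, but it has the least control over each position. The chosen plan sets two bromines on vanillin by well-established chemistry and the third under the control of substituents on a protected arene.

Key step: step 5

Remark on the chemistry: from 4 to 13 the C4' oxygen of ring B is carried as a pivalate in place of a methyl ether; the carbon skeletons of 8 and 10 and the bonds formed in step 5 are unaffected by this.

## Route

Step 1
Reactants: 1 vanillin
Product: 3 2,3-dibromo-4-hydroxy-5-methoxybenzaldehyde (5,6-dibromovanillin), via 5-bromovanillin 2 (not isolated)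
Conditions: Br2 (1.05 equiv), AcOH, rt; then NaOAc (2.5 equiv), Fe powder (cat.), Br2 (1.2 equiv), rt to 40 °C
Reagents that add atoms: bromine, BrBr
Why: Electrophilic aromatic bromination, twice in one pot: the first bromine enters ortho to the free phenol (its para position is blocked by the formyl group), the second enters para to the methoxy group, the only remaining site with a para oxygen; FeBr3 formed in the flask supplies the stronger electrophile that the deactivated monobromide 2 needs.

Step 2
Reactants: 3 2,3-dibromo-4-hydroxy-5-methoxybenzaldehyde
Product: 4 2,3-dibromo-4-formyl-6-methoxyphenyl pivalate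
Conditions: t-BuCOCl (1.2 equiv), Et3N, DMAP (cat.), CH2Cl2, 0 °C to rt
Reagents that add atoms: pivaloyl chloride, CC(C)(C)C(=O)Cl
Why: O-acylation of an acidic phenol under nucleophilic catalysis; the hindered acyl group resists the later acetylide, acid and bromine, makes ring B a poorer nucleophile, and is lost in the hydride step 9.

Step 3
Reactants: 4 2,3-dibromo-4-formyl-6-methoxyphenyl pivalate; 5 methyl propiolate
Product: 7 methyl 4-[2,3-dibromo-5-methoxy-4-(pivaloyloxy)phenyl]-4-hydroxybut-2-ynoate (racemic), via methyl 3-lithiopropiolate 6 (not isolated)
Conditions: 5 (1.3 equiv), LiN(SiMe3)2 (1.25 equiv), THF, −78 °C; then 4 in THF, −78 °C; AcOH quench at −78 °C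
Reagents that add atoms: none
Why: 1,2-Addition of a lithium acetylide to an aldehyde; the silylamide base deprotonates the alkyne without halogen–metal exchange at the aryl bromides, and quenching cold keeps the alkoxide from attacking the pivalate. The carbinol centre is formed without control and is racemic, which does not matter because step 4 removes it.

Step 4
Reactants: 7 methyl 4-[2,3-dibromo-5-methoxy-4-(pivaloyloxy)phenyl]-4-hydroxybut-2-ynoate
Product: 8 methyl 4-[2,3-dibromo-5-methoxy-4-(pivaloyloxy)phenyl]-4-oxobut-2-ynoate
Conditions: activated MnO2 (15 equiv), CH2Cl2, rt
Reagents that add atoms: none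
Why: MnO2 oxidation of an alcohol that is both benzylic and propargylic; the neutral heterogeneous oxidant leaves no nucleophile in solution that could add to the very electrophilic ynone ester.

Step 5
Reactants: 8 methyl 4-[2,3-dibromo-5-methoxy-4-(pivaloyloxy)phenyl]-4-oxobut-2-ynoate; 9 2,3-dimethoxybuta-1,3-diene
Product: 10 methyl 2-[2,3-dibromo-5-methoxy-4-(pivaloyloxy)benzoyl]-4,5-dimethoxycyclohexa-1,4-diene-1-carboxylate
Conditions: 9 (2 equiv), BHT (cat.), toluene, 80–100 °C, sealed tube, N2; excess 9 and solvent removed in vacuo, crude 10 used at once
Reagents that add atoms: none
Why: This is a thermal Diels–Alder reaction of normal electron demand: the HOMO of the bis(enol ether) diene 9, in its s-cis conformer, combines suprafacially with the LUMO of the alkyne of 8, which is lowered by both the ketone and the ester, so that C1–C2 and C5–C6 form in one concerted, possibly asynchronous, event. The closest known reaction type is the cycloaddition of 2,3-dialkoxybutadienes with acetylenic esters and ketones such as acetylenedicarboxylates, which gives 4,5-dialkoxycyclohexa-1,4-dienes that are then dehydrogenated to 4,5-dialkoxyphthalate-type arenes. The six-membered carbocycle of ring A is closed by an intermolecular [4+2] annulation in which the four diene carbons become C2 to C5 and the two alkyne carbons become C1 and C6, so no chain cyclisation with a ring-size or exo/endo question is involved. No stereocentre is formed, because C1 and C6 end as the sp2 carbons of a double bond and C2 and C5 are CH2 groups. No regiocontrol is needed, since 9 is C2-symmetric and both orientations give the same adduct. The chemoselectivity that is needed, reaction at the alkyne only, follows from its being the only electron-poor and accessible π bond, and the tetrasubstituted C1=C6 alkene of 10 is too hindered to take up a second diene. The adduct is a bis(enol ether) that hydrolyses with acid and aromatises in air, so acid is excluded, a radical inhibitor keeps 9 from polymerising, and the excess of 9 is removed before the oxidant of step 6 is added.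

Step 6
Reactants: 10 methyl 2-[2,3-dibromo-5-methoxy-4-(pivaloyloxy)benzoyl]-4,5-dimethoxycyclohexa-1,4-diene-1-carboxylate
Product: 11 methyl 2-[2,3-dibromo-5-methoxy-4-(pivaloyloxy)benzoyl]-4,5-dimethoxybenzoate
Conditions: DDQ (1.1 equiv), toluene, 0 °C to rt
Reagents that add atoms: none
Why: Quinone dehydrogenation of a 1,4-cyclohexadiene: hydride abstraction from a doubly allylic CH2 gives a cation stabilised by a methoxy group, and proton loss gives the arene; aromatisation is the driving force.

Step 7
Reactants: 11 methyl 2-[2,3-dibromo-5-methoxy-4-(pivaloyloxy)benzoyl]-4,5-dimethoxybenzoate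
Product: 12 methyl 2-[2,3-dibromo-5-methoxy-4-(pivaloyloxy)benzyl]-4,5-dimethoxybenzoate
Conditions: Et3SiH (4 equiv), CF3CO2H–CH2Cl2 (1:1), CF3SO3H (cat.), 0 °C to rt
Reagents that add atoms: none
Why: Ionic hydrogenation (Kursanov–Parnes reduction): the protonated diaryl ketone takes a hydride from the silane, the benzhydrol ionises to a cation stabilised by the para C3 methoxy group of ring A, and a second hydride gives the CH2 bridge. This is the usual method for (4-alkoxyphenyl)(2-haloaryl) ketones and spares the ester, the pivalate and the aryl bromides, which dissolving metals or hydrogenolysis would not.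

Step 8
Reactants: 12 methyl 2-[2,3-dibromo-5-methoxy-4-(pivaloyloxy)benzyl]-4,5-dimethoxybenzoate
Product: 13 methyl 3-bromo-2-[2,3-dibromo-5-methoxy-4-(pivaloyloxy)benzyl]-4,5-dimethoxybenzoate
Conditions: Br2 (1.05 equiv), AcOH, rt, dark
Reagents that add atoms: bromine, BrBr
Why: Electrophilic aromatic bromination: C5 is ortho to the C4 methoxy group and to the benzylic CH2 and only meta to the ester, C2 is ortho to the ester, and C6' of ring B is deactivated by two bromines and by the meta acyloxy group, so substitution should occur at C5. Ring bromination ortho to a methoxy group and meta to a carbonyl group is a known pattern for 3,4-dimethoxyaryl carbonyl compounds; polar conditions in the dark avoid radical attack on the bridge.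

Step 9
Reactants: 13 methyl 3-bromo-2-[2,3-dibromo-5-methoxy-4-(pivaloyloxy)benzyl]-4,5-dimethoxybenzoate
Product: 14 2,3-dibromo-4-[2-bromo-6-(hydroxymethyl)-3,4-dimethoxybenzyl]-6-methoxyphenol
Conditions: i-Bu2AlH (5 equiv), CH2Cl2, −78 to 0 °C; aq. KNaC4H4O6 (potassium sodium tartrate) work-up
Reagents that add atoms: none
Why: Aluminium hydride reduction of an aryl ester to the benzylic alcohol; the same reagent cleaves the aryl pivalate, so ring B leaves the step as its free C4' phenol, and aryl bromides are inert to i-Bu2AlH at these temperatures.

Step 10
Reactants: 14 2,3-dibromo-4-[2-bromo-6-(hydroxymethyl)-3,4-dimethoxybenzyl]-6-methoxyphenol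
Product: 16 3-bromo-4-(2,3-dibromo-4,5-dihydroxybenzyl)-5-(hydroxymethyl)benzene-1,2-diol (target), via bromomethyl tetraphenol 15 (not isolated)
Conditions: BBr3 (8 equiv), CH2Cl2, −78 °C to rt; then H2O–acetone, 0 °C to rt, argon, high dilution
Reagents that add atoms: water, O
Why: Lewis acid cleavage of aryl methyl ethers (complexation at oxygen, then SN2 attack of bromide on the methyl group); the same conditions convert the p-alkoxybenzylic alcohol into the benzylic bromide 15. Because its CH2Br is para to the C4 hydroxyl, 15 solvolyses in water through a p-quinone methide to the hydroxymethyl group; dilute, oxygen-free hydrolysis limits benzylation of other molecules and oxidation of the catechols.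

## Compound list

1 | vanillin | COc1cc(C=O)ccc1O | starting material
2 | 5-bromovanillin (3-bromo-4-hydroxy-5-methoxybenzaldehyde) | COc1cc(C=O)cc(Br)c1O | intermediate
3 | 2,3-dibromo-4-hydroxy-5-methoxybenzaldehyde (5,6-dibromovanillin) | COc1cc(C=O)c(Br)c(Br)c1O | intermediate
4 | 2,3-dibromo-4-formyl-6-methoxyphenyl pivalate | COc1cc(C=O)c(Br)c(Br)c1OC(=O)C(C)(C)C | intermediate
5 | methyl propiolate | COC(=O)C#C | starting material
6 | methyl 3-lithiopropiolate | COC(=O)C#C[Li] | intermediate
7 | methyl 4-[2,3-dibromo-5-methoxy-4-(pivaloyloxy)phenyl]-4-hydroxybut-2-ynoate (racemic) | COC(=O)C#CC(O)c1cc(OC)c(OC(=O)C(C)(C)C)c(Br)c1Br | intermediate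
8 | methyl 4-[2,3-dibromo-5-methoxy-4-(pivaloyloxy)phenyl]-4-oxobut-2-ynoate | COC(=O)C#CC(=O)c1cc(OC)c(OC(=O)C(C)(C)C)c(Br)c1Br | intermediate
9 | 2,3-dimethoxybuta-1,3-diene | COC(=C)C(=C)OC | starting material
10 | methyl 2-[2,3-dibromo-5-methoxy-4-(pivaloyloxy)benzoyl]-4,5-dimethoxycyclohexa-1,4-diene-1-carboxylate | COC(=O)C1=C(C(=O)c2cc(OC)c(OC(=O)C(C)(C)C)c(Br)c2Br)CC(OC)=C(OC)C1 | intermediate
11 | methyl 2-[2,3-dibromo-5-methoxy-4-(pivaloyloxy)benzoyl]-4,5-dimethoxybenzoate | COC(=O)c1cc(OC)c(OC)cc1C(=O)c1cc(OC)c(OC(=O)C(C)(C)C)c(Br)c1Br | intermediate
12 | methyl 2-[2,3-dibromo-5-methoxy-4-(pivaloyloxy)benzyl]-4,5-dimethoxybenzoate | COC(=O)c1cc(OC)c(OC)cc1Cc1cc(OC)c(OC(=O)C(C)(C)C)c(Br)c1Br | intermediate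
13 | methyl 3-bromo-2-[2,3-dibromo-5-methoxy-4-(pivaloyloxy)benzyl]-4,5-dimethoxybenzoate | COC(=O)c1cc(OC)c(OC)c(Br)c1Cc1cc(OC)c(OC(=O)C(C)(C)C)c(Br)c1Br | intermediate
14 | 2,3-dibromo-4-[2-bromo-6-(hydroxymethyl)-3,4-dimethoxybenzyl]-6-methoxyphenol | OCc1cc(OC)c(OC)c(Br)c1Cc1cc(OC)c(O)c(Br)c1Br | intermediate
15 | 3-bromo-5-(bromomethyl)-4-(2,3-dibromo-4,5-dihydroxybenzyl)benzene-1,2-diol | BrCc1cc(O)c(O)c(Br)c1Cc1cc(O)c(O)c(Br)c1Br | intermediate
16 | 3-bromo-4-(2,3-dibromo-4,5-dihydroxybenzyl)-5-(hydroxymethyl)benzene-1,2-diol | OCc1cc(O)c(O)c(Br)c1Cc1cc(O)c(O)c(Br)c1Br | target

## Step count and least certain steps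

Total step count: 10. Longest linear sequence: 10 steps, from 1 to 16; 5 and 9 are commercial and enter in steps 3 and 5.

Step 5 (key step). The likeliest failure is loss of the electron-rich diene by polymerisation or by hydrolysis on traces of acid before it has found the hindered alkyne, together with slow decomposition of the ynone on prolonged heating. The fallback sets out from 7 and returns at 11, keeping the same two new bonds but using an alkene as dienophile. Amine-catalysed redox isomerisation of the γ-hydroxy ynoate (Et3N cat., THF, rt to 50 °C) should give methyl (E)-4-[2,3-dibromo-5-methoxy-4-(pivaloyloxy)phenyl]-4-oxobut-2-enoate F1, a stable and reactive aroylacrylate. Its [4+2] cycloaddition with 9 (toluene, 60–80 °C) should give racemic methyl trans-6-[2,3-dibromo-5-methoxy-4-(pivaloyloxy)benzoyl]-3,4-dimethoxycyclohex-3-ene-1-carboxylate F2, and twofold dehydrogenation (DDQ, 2.5 equiv, dioxane, 80 °C) should give 11.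

Step 7. The likeliest failure is capture of the intermediate benzhydrol or its cation by the neighbouring ester (lactonisation), which stalls the reduction at the alcohol oxidation level or splits the material between ester and acid. The fallback sets out from 11 and returns at 12, and makes the lactone on purpose. NaBH4 (THF–MeOH, 0 °C) reduces the ketone and the carbinol closes onto the ester to give racemic 3-[2,3-dibromo-5-methoxy-4-(pivaloyloxy)phenyl]-5,6-dimethoxyisobenzofuran-1(3H)-one F3. Ionic hydrogenolysis of its doubly benzylic C–O bond (Et3SiH, CF3SO3H, CH2Cl2, 0 °C to rt) gives 2-[2,3-dibromo-5-methoxy-4-(pivaloyloxy)benzyl]-4,5-dimethoxybenzoic acid F4, and alkylation of the carboxylate (MeI, KHCO3, DMF, rt) gives 12.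

Step 10. The likeliest failure is benzylation of a second molecule by the p-hydroxybenzylic bromide, cation or quinone methide during the Lewis acid treatment or the hydrolysis, and air oxidation of the catechols in the aqueous phase. The fallback sets out from 14 and returns at 16, and carries the C1 arm through the demethylation as an aldehyde, which has no benzylic leaving group. MnO2 (CH2Cl2, rt) oxidises the benzylic alcohol to 3-bromo-2-(2,3-dibromo-4-hydroxy-5-methoxybenzyl)-4,5-dimethoxybenzaldehyde F5. BBr3 (CH2Cl2, −78 °C to rt, aqueous quench) gives 3-bromo-2-(2,3-dibromo-4,5-dihydroxybenzyl)-4,5-dihydroxybenzaldehyde F6, and NaBH4 (THF–H2O, 0 °C, then buffered to about pH 6) reduces the aldehyde to 16.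

Step 3. The likeliest failure is acyl transfer from the activated aryl pivalate to the lithium alkoxide, or self-condensation of the lithiated propiolate if the temperature rises above −78 °C. The fallback sets out from 4 and returns at 7, and avoids a stoichiometric base. Methyl 3-(trimethylsilyl)propiolate with catalytic Bu4NF (THF, −20 °C) transfers the alkynyl group to the aldehyde under fluoride catalysis and gives methyl 4-[2,3-dibromo-5-methoxy-4-(pivaloyloxy)phenyl]-4-(trimethylsilyloxy)but-2-ynoate F7, and mild acid work-up (citric acid, MeOH–H2O) gives 7.

## Further compounds

F1 | step 5 | methyl (E)-4-[2,3-dibromo-5-methoxy-4-(pivaloyloxy)phenyl]-4-oxobut-2-enoate | COC(=O)/C=C/C(=O)c1cc(OC)c(OC(=O)C(C)(C)C)c(Br)c1Br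
F2 | step 5 | methyl trans-6-[2,3-dibromo-5-methoxy-4-(pivaloyloxy)benzoyl]-3,4-dimethoxycyclohex-3-ene-1-carboxylate (racemic, one enantiomer drawn) | COC(=O)[C@H]1CC(OC)=C(OC)C[C@@H]1C(=O)c1cc(OC)c(OC(=O)C(C)(C)C)c(Br)c1Br
F3 | step 7 | 3-[2,3-dibromo-5-methoxy-4-(pivaloyloxy)phenyl]-5,6-dimethoxyisobenzofuran-1(3H)-one (racemic) | O=C1OC(c2cc(OC)c(OC(=O)C(C)(C)C)c(Br)c2Br)c2cc(OC)c(OC)cc21
F4 | step 7 | 2-[2,3-dibromo-5-methoxy-4-(pivaloyloxy)benzyl]-4,5-dimethoxybenzoic acid | OC(=O)c1cc(OC)c(OC)cc1Cc1cc(OC)c(OC(=O)C(C)(C)C)c(Br)c1Br
F5 | step 10 | 3-bromo-2-(2,3-dibromo-4-hydroxy-5-methoxybenzyl)-4,5-dimethoxybenzaldehyde | O=Cc1cc(OC)c(OC)c(Br)c1Cc1cc(OC)c(O)c(Br)c1Br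
F6 | step 10 | 3-bromo-2-(2,3-dibromo-4,5-dihydroxybenzyl)-4,5-dihydroxybenzaldehyde | O=Cc1cc(O)c(O)c(Br)c1Cc1cc(O)c(O)c(Br)c1Br
F7 | step 3 | methyl 4-[2,3-dibromo-5-methoxy-4-(pivaloyloxy)phenyl]-4-(trimethylsilyloxy)but-2-ynoate (racemic) | COC(=O)C#CC(O[Si](C)(C)C)c1cc(OC)c(OC(=O)C(C)(C)C)c(Br)c1Br
A1 | alternative 1 | 2-(benzyloxy)-4-(2,3-dibromo-4,5-dimethoxybenzyl)-5-(methoxymethyl)phenol | COCc1cc(O)c(OCc2ccccc2)cc1Cc1cc(OC)c(OC)c(Br)c1Br
A2 | alternative 1 | 5-(benzyloxy)-2-(methoxymethyl)-4H-pyran-4-one | COCc1cc(=O)c(OCc2ccccc2)co1
A3 | alternative 1 | [2-(2,3-dibromo-4,5-dimethoxyphenyl)ethyl]triphenylphosphonium bromide | COc1cc(CC[P+](c2ccccc2)(c2ccccc2)c2ccccc2)c(Br)c(Br)c1OC.[Br-]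
A4 | alternative 2 | 7-bromo-1-(2,3-dibromo-4,5-dimethoxyphenyl)-5,6-dimethoxy-1,3-dihydroisobenzofuran (racemic) | COc1cc2c(c(Br)c1OC)C(OC2)c1cc(OC)c(OC)c(Br)c1Br
A5 | alternative 2 | 2-bromo-1-[(2,3-dibromo-4,5-dimethoxyphenyl)(methoxymethoxy)methyl]-3,4-dimethoxybenzene (racemic) | COCOC(c1ccc(OC)c(OC)c1Br)c1cc(OC)c(OC)c(Br)c1Br
A6 | alternative 2 | [3-bromo-2-(2,3-dibromo-4,5-dimethoxybenzyl)-4,5-dimethoxyphenyl]methanol | OCc1cc(OC)c(OC)c(Br)c1Cc1cc(OC)c(OC)c(Br)c1Br
A7 | alternative 3 | methyl 3-bromo-2-(2,3-dibromo-4-hydroxy-5-methoxybenzyl)-4-hydroxy-5-methoxybenzoate | COC(=O)c1cc(OC)c(O)c(Br)c1Cc1cc(OC)c(O)c(Br)c1Br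
A8 | alternative 3 | methyl 4-hydroxy-2-(4-hydroxy-3-methoxybenzyl)-5-methoxybenzoate | COC(=O)c1cc(OC)c(O)cc1Cc1ccc(O)c(OC)c1
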